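The earlier runs and the new flask come from a simulation on assumed constants, and the scatter is random.

The ratio to watch is P: mono adduct made per minute over mono adduct used up per minute.

| flask | substrate | reagent | remark | time |
|---|---|---|---|---|
| dawn | 1 M | 1 M | run made earlier |  |
| summer | 1.5 M | 1 M | run made earlier |  |
| autumn | 2 M | 2 M | run made earlier |  |
| flask | 2.0 M | 1.00 M |  | 25 min |
- dawn (time / min: mono adduct / %, bis adduct / %): 1.33: 1.3, 0.1; 3.00: 3.4, 0; 6.00: 6.3, 1.2; 15.0: 13.4, 1.3
- summer (time / min: mono adduct / %, bis adduct / %): 1.33: 1.4, 0; 3.00: 3.1, 0.4; 6.00: 7.1, 0.5; 15.0: 11.2, 2.1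
- autumn (time / min: mono adduct / %, bis adduct / %): 4.00: 8.2, 1.0; 8.00: 13.1, 1.6; 12.0: 16.6, 2.8; 15.0: 18.4, 4.8

(scatter of a reading: 0.5 percentage points)

- equivalents of reagent to substrate, everything else as given, that leave most mono adduct at 25 min
- the amount of mono adduct then, in percent of the substrate charged
- the amount of mono adduct with the amounts as given

Substrate takes up reagent to give mono adduct, which takes up more reagent to give bis adduct. Dawn and summer, at 1 M and 1.5 M substrate, have converted 7.50% and 7.60% at 6.00 min, so I take conversion per minute as free of substrate. The autumn run, with twice the reagent of dawn, converts 1.84 times as fast, so I take both steps as first order in reagent. Reagent then cancels: P = c_substrate/(s·c_mono adduct), with s the selectivity factor, the second step's constant over the first's. Bis adduct is roughly s times half the mono adduct times the conversion, so the last autumn reading gives s = 2.25, with 0.5 percentage points of scatter on 4.8% of bis adduct.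

Where is mono adduct highest? At P = one, which I reckon at 23.2% mono adduct with 52.3% substrate left.

What charge gets there in 25 min? Early autumn gives a first constant of 1.92 × 10⁻⁴ M⁻¹ s⁻¹; allowing for reagent consumed, I get 1.49 equiv.

And the flask as charged? I reckon an exposure, first constant times c_reagent integrated over time, of 0.223, then 15.6% mono adduct, and P = 2.28: short of the crossing.

The forecast differs on the peak, with 2 equiv, 30% and 15.5%, from a ratio of constants of 1.4, “though poorly defined”.

The simulation gives 1.54 equiv, 23.2% and 15.4%.

    substrate + reagent → mono adduct + by-product (k = 2.00 × 10⁻⁴ M⁻¹ s⁻¹)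
    bis adduct + by-product → side product (k = 2.70 × 10⁻⁴ M⁻¹ s⁻¹)
    reagent + mono adduct → bis adduct + by-product (k = 4.50 × 10⁻⁴ M⁻¹ s⁻¹)
    reagent + bis adduct → over-reaction product (k = 7.20 × 10⁻⁴ M⁻¹ s⁻¹)

At the best charge, substrate 52.3% and mono adduct 23.2% put P at 1.00. The flask as charged is not at rest at 25 min: reagent stands at 50% of its charge, and P from its contents is 2.32. Ten times the time takes mono adduct to 21.3% and substrate to 66.3%, with reagent at 0.0597% of its charge and P still above one, at 1.38.

For the same charges stopped at 6.0 min, P should be near 6.44. The neighbour flask holds substrate 93.5% and mono adduct 6.00%, which makes P 6.93.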